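Ring A (chamigrane numbering) is disconnected at its C7–C8 bond. The exocyclic C7=C14 methylene, the C8 methylene and the C9 oxygen of ring A form a β,γ-unsaturated carbonyl array, the retron of a Conia-ene reaction. A gold-catalysed 6-exo-dig attack of a C8 silyl enol ether on a C6-bound ethynyl group closes ring A between the quaternary carbons C6 and C11 and delivers the methylene and the C9 ketone in one operation, with the C10 bromine already in place and then equilibrated. The precursor is a monocyclic ethynylcyclohexene oxide with an α-bromo methyl ketone side chain; its epoxide later becomes the trans-diaxial C2 chloride and C3 bromide of ring B.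

Key step: step 8

Remark (numbering): ring B is C1–C6 (C2 bears chlorine, C3 bromine and the methyl C15); ring A is C6–C11 (C7 bears the C14 methylene, C9 the acetate, C10 bromine, C11 the geminal methyls). The same labels are used for the corresponding carbons of the open-chain precursors.

Remark (assumption): the oxazaborolidinium-catalysed Diels–Alder reaction of step 3 is assumed to show the facial sense usual for 2-substituted acroleins, so that the (S)-catalyst gives (S)-7. Were the sense opposite, the (R)-catalyst would be used with no other change.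

Step 1
Reactants: 1 4-methylpent-3-en-2-ol (racemic); 2 propargyl bromide
Product: 3 2-methyl-4-(prop-2-yn-1-yloxy)pent-2-ene (racemic)
Conditions: NaH, THF/DMF, 0 °C → rt
Reagents that add atoms: none
Why: Williamson ether synthesis, SN2 attack of the sodium alkoxide on the primary propargylic bromide; the carbinol stereocentre is left racemic because step 2 destroys it.

Step 2
Reactants: 3
Product: 5 (4E)-3,3-dimethyl-2-methylidenehex-4-enal, via allenyl ether 4 (not isolated)
Conditions: KOt-Bu (20 mol %), THF, rt; then toluene, 100 °C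
Reagents that add atoms: none
Why: Base-catalysed isomerisation of the propargyl ether to the allenyl ether is followed by an allenyl-ether Claisen rearrangement ([3,3]) through a chair with the carbinol methyl equatorial, which forms the C6–C11 bond and the quaternary C11, gives the (E)-propenyl chain and unveils the 2-substituted acrolein; no stereocentre remains.

Step 3
Reactants: 5; 6 isoprene
Product: 7 (1S)-4-methyl-1-[(3E)-2-methylpent-3-en-2-yl]cyclohex-3-ene-1-carbaldehyde
Conditions: (S)-3,3-diphenyl-1-(2-methylphenyl)tetrahydro-1H,3H-pyrrolo[1,2-c][1,3,2]oxazaborole (20 mol %), Tf2NH (16 mol %), CH2Cl2, −78 → −40 °C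
Reagents that add atoms: none
Why: Enantioselective Diels–Alder reaction of a 2-substituted acrolein under chiral oxazaborolidinium catalysis: the formyl-bound Lewis acid shields one face of the enal, isoprene adds with para regiochemistry (C6 1,4 to the methyl-bearing C3), and the C6 quaternary stereocentre is thereby set as (S)-7 (see the remark on the facial sense).

Step 4
Reactants: 7; 8 dimethyl (1-diazo-2-oxopropyl)phosphonate (Ohira–Bestmann reagent)
Product: 9 (4R)-4-ethynyl-1-methyl-4-[(3E)-2-methylpent-3-en-2-yl]cyclohex-1-ene
Conditions: K2CO3, MeOH, 0 °C → rt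
Reagents that add atoms: none
Why: Seyferth–Gilbert homologation with the Ohira–Bestmann reagent: the α-quaternary aldehyde cannot enolise, so C6 is safe under K2CO3/MeOH, and the diazoalkene formed by Horner–Wadsworth–Emmons-type olefination loses N2 with 1,2-hydride shift to give the terminal alkyne (C7≡C14).

Step 5
Reactants: 9
Product: 11 (1S,4R,6R)-4-ethynyl-1-methyl-4-[(3E)-2-methylpent-3-en-2-yl]-7-oxabicyclo[4.1.0]heptane, via ring bromohydrin 10 (not isolated)
Conditions: NBS (1.05 equiv), THF/H2O, 0 °C; then K2CO3, MeOH, rt
Reagents that add atoms: water, O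
Why: Bromohydrin formation and base-induced epoxide closure: the trisubstituted ring alkene reacts before the hindered disubstituted chain alkene and the alkyne, ring B is locked with the tert-alkyl group equatorial and the slim ethynyl group axial, only the bromonium ion on the ethynyl face can open in both the Markovnikov and the trans-diaxial (Fürst–Plattner) sense (water at C3 from the opposite face, as in the bromohydrin route to trans-limonene oxide), and closure with inversion at C2 puts the epoxide on the face opposite to ethynyl, which fixes C2 and C3 relative to C6.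

Step 6
Reactants: 11
Product: 13 3-bromo-4-[(1R,3R,6S)-3-ethynyl-6-methyl-7-oxabicyclo[4.1.0]heptan-3-yl]-4-methylpentan-2-one (both epimers at the CHBr carbon C10), via side-chain bromohydrin 12 (not isolated)
Conditions: NBS, DMSO/H2O, 0 °C → rt; then IBX (2-iodoxybenzoic acid), rt
Reagents that add atoms: N-bromosuccinimide, O=C1CCC(=O)N1Br; water, O (relayed through the solvent dimethyl sulfoxide, CS(C)=O)
Why: Bromohydrin formation in aqueous DMSO and IBX oxidation in the same pot: the oxygen nucleophile opens the bromonium ion of the chain alkene at C9, away from the quaternary C11, so bromine ends on C10 and the carbonyl on C9 without any regiochemical ambiguity of enolisation, the neutral medium spares epoxide and alkyne, and C10 is formed as both epimers, to be corrected in step 8.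

Step 7
Reactants: 13
Product: 14 tert-butyl{[3-bromo-4-[(1R,3R,6S)-3-ethynyl-6-methyl-7-oxabicyclo[4.1.0]heptan-3-yl]-4-methylpent-1-en-2-yl]oxy}dimethylsilane (both C10 epimers)
Conditions: LiN(SiMe3)2, THF, −78 °C; then t-BuMe2SiOTf
Reagents that add atoms: tert-butyldimethylsilyl trifluoromethanesulfonate, CC(C)(C)[Si](C)(C)OS(=O)(=O)C(F)(F)F
Why: Kinetic enolisation and O-silylation: the hindered amide removes a proton from the unhindered C8 methyl group and not the C10–H shielded by the quaternary C11 (the standard route from α-bromo ketones to 2-silyloxyallyl bromides), ketone deprotonation is faster than that of the alkyne C–H, and trapping at −78 °C leaves the epoxide intact.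

Step 8
Reactants: 14
Product: 16 (2R,3S,6R,10R)-10-bromo-2,3-epoxychamigr-7(14)-en-9-one, via C10-epimer mixture 15 (not isolated)
Conditions: Ph3PAuNTf2 (5 mol %), CH2Cl2/MeOH (10:1), rt; then n-Bu4NBr, MeCN, 50 °C
Reagents that add atoms: tetrabutylammonium bromide, CCCC[N+](CCCC)(CCCC)CCCC.[Br-] (degenerate exchange of the C10 bromine)
Why: Gold-catalysed Conia-ene-type carbocyclisation of a silyl enol ether onto a terminal alkyne: cationic monovalent gold binds the C7≡C14 triple bond, C8 of the enol ether attacks the internal carbon C7 anti to gold, and methanol removes the silyl group and protonates the vinyl–gold bond, which leaves the exocyclic C7=C14 methylene and the C9 ketone unconjugated. Ring A closes in the 6-exo-dig mode between the two quaternary carbons C6 and C11, whose substituents hold the chain in a reactive fold, while the Markovnikov preference of the terminal alkyne excludes the 7-endo path. The new C7–C8 bond creates no stereocentre, C6 is untouched, and C10 arrives as both epimers (15). Bromide then exchanges the C10 bromine (SN2 or debromination–rebromination through the C9–C10 enolate, never through the C8 enol, so the alkene stays exocyclic) and should funnel the mixture towards (10R)-16, the epimer with equatorial bromine in the ring-A chair that places the C14 methylene over the C1–C2 edge of ring B. That edge carries no axial group as long as C2 is part of the epoxide, which is why chlorine is put on C2 only in step 10. The step needs chemoselectivity for the enol ether over the epoxide and the allylic C10–Br bond, secured by a silver-free, weakly oxophilic gold catalyst at room temperature.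

Step 9
Reactants: 16
Product: 18 (2R,3S,6R,9S,10R)-10-bromo-2,3-epoxychamigr-7(14)-en-9-yl acetate, via aluminium alkoxide 17 (not isolated)
Conditions: i-Bu2AlH, CH2Cl2, −78 °C; then Ac2O, pyridine, DMAP, −78 °C → rt
Reagents that add atoms: acetic anhydride, CC(=O)OC(C)=O
Why: Hydride reduction of the α-bromo ketone and acetylation of the aluminium alkoxide in the same pot: the axial C11 methyl group blocks axial attack at C9, so the bulky hydride enters equatorially and gives the axial C9–O bond cis to the equatorial C10 bromine (9S), the usual outcome for 2-bromo-3,3-dialkylcyclohexanones, and the epoxide and the C–Br bond are inert at −78 °C.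

Step 10
Reactants: 18
Product: 19 (2S,3S,6R,9S,10R)-10-bromo-2-chloro-3-hydroxychamigr-7(14)-en-9-yl acetate
Conditions: LiCl, AcOH, THF, rt → 40 °C
Reagents that add atoms: lithium chloride, [Li+].[Cl-]
Why: Nucleophilic opening of the epoxide by chloride under weakly acidic buffering: in the locked ring B the SN2 attack at the secondary C2 from the C7 face is the trans-diaxial (Fürst–Plattner) path, as for 5α,6α-epoxy steroids, so C2 is inverted to the axial (2S)-chloride and C3 keeps its oxygen as the axial tertiary alcohol, while acetate, C10 bromide and the C7 methylene do not react with LiCl/AcOH.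

Step 11
Reactants: 19
Product: 20 9-acetylisoobtusol, (2S,3S,6R,9S,10R)-3,10-dibromo-2-chlorochamigr-7(14)-en-9-yl acetate
Conditions: 1-bromo-N,N,2-trimethylprop-1-en-1-amine, CH2Cl2, 0 °C → rt
Reagents that add atoms: 1-bromo-N,N,2-trimethylprop-1-en-1-amine, CC(C)=C(Br)N(C)C
Why: Deoxybromination of a tertiary alcohol with an α-bromoenamine under neutral conditions: the alkoxyiminium group ionises with assistance of the antiperiplanar C2 chlorine (chloronium ion), bromide opens it at the tertiary C3 in the Markovnikov and trans-diaxial sense, so C3 is substituted with retention, and no free acid is present that could add to or isomerise the C7 methylene.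

Compound list

1 | 4-methylpent-3-en-2-ol (racemic) | CC(O)C=C(C)C | starting material
2 | propargyl bromide (3-bromoprop-1-yne) | C#CCBr | starting material
3 | 2-methyl-4-(prop-2-yn-1-yloxy)pent-2-ene (racemic) | CC(C)=CC(C)OCC#C | intermediate
4 | 2-methyl-4-(propa-1,2-dien-1-yloxy)pent-2-ene (allenyl ether, racemic) | CC(C)=CC(C)OC=C=C | intermediate
5 | (4E)-3,3-dimethyl-2-methylidenehex-4-enal | C/C=C/C(C)(C)C(=C)C=O | intermediate
6 | isoprene | C=CC(C)=C | starting material
7 | (1S)-4-methyl-1-[(3E)-2-methylpent-3-en-2-yl]cyclohex-3-ene-1-carbaldehyde | C/C=C/C(C)(C)[C@@]1(C=O)CC=C(C)CC1 | intermediate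
8 | dimethyl (1-diazo-2-oxopropyl)phosphonate | CC(=O)C(=[N+]=[N-])P(=O)(OC)OC | starting material
9 | (4R)-4-ethynyl-1-methyl-4-[(3E)-2-methylpent-3-en-2-yl]cyclohex-1-ene | C/C=C/C(C)(C)[C@@]1(C#C)CC=C(C)CC1 | intermediate
10 | (1S,2S,4R)-2-bromo-4-ethynyl-1-methyl-4-[(3E)-2-methylpent-3-en-2-yl]cyclohexan-1-ol | C/C=C/C(C)(C)[C@]1(C#C)CC[C@](C)(O)[C@@H](Br)C1 | intermediate
11 | (1S,4R,6R)-4-ethynyl-1-methyl-4-[(3E)-2-methylpent-3-en-2-yl]-7-oxabicyclo[4.1.0]heptane | C/C=C/C(C)(C)[C@]1(C#C)CC[C@]2(C)O[C@@H]2C1 | intermediate
12 | 3-bromo-4-[(1R,3R,6S)-3-ethynyl-6-methyl-7-oxabicyclo[4.1.0]heptan-3-yl]-4-methylpentan-2-ol (anti-addition bromohydrin, both diastereomers relative to the ring) | CC(O)C(Br)C(C)(C)[C@]1(C#C)CC[C@]2(C)O[C@@H]2C1 | intermediate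
13 | 3-bromo-4-[(1R,3R,6S)-3-ethynyl-6-methyl-7-oxabicyclo[4.1.0]heptan-3-yl]-4-methylpentan-2-one (both C10 epimers) | CC(=O)C(Br)C(C)(C)[C@]1(C#C)CC[C@]2(C)O[C@@H]2C1 | intermediate
14 | tert-butyl{[3-bromo-4-[(1R,3R,6S)-3-ethynyl-6-methyl-7-oxabicyclo[4.1.0]heptan-3-yl]-4-methylpent-1-en-2-yl]oxy}dimethylsilane (both C10 epimers) | C=C(O[Si](C)(C)C(C)(C)C)C(Br)C(C)(C)[C@]1(C#C)CC[C@]2(C)O[C@@H]2C1 | intermediate
15 | (2R,3S,6R)-10-bromo-2,3-epoxychamigr-7(14)-en-9-one (kinetic mixture of both C10 epimers) | C=C1CC(=O)C(Br)C(C)(C)[C@@]12CC[C@]3(C)O[C@@H]3C2 | intermediate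
16 | (2R,3S,6R,10R)-10-bromo-2,3-epoxychamigr-7(14)-en-9-one | C=C1CC(=O)[C@H](Br)C(C)(C)[C@@]12CC[C@]3(C)O[C@@H]3C2 | intermediate
17 | diisobutylaluminium (2R,3S,6R,9S,10R)-10-bromo-2,3-epoxychamigr-7(14)-en-9-olate | C=C1C[C@H](O[Al](CC(C)C)CC(C)C)[C@H](Br)C(C)(C)[C@@]12CC[C@]3(C)O[C@@H]3C2 | intermediate
18 | (2R,3S,6R,9S,10R)-10-bromo-2,3-epoxychamigr-7(14)-en-9-yl acetate | C=C1C[C@H](OC(C)=O)[C@H](Br)C(C)(C)[C@@]12CC[C@]3(C)O[C@@H]3C2 | intermediate
19 | (2S,3S,6R,9S,10R)-10-bromo-2-chloro-3-hydroxychamigr-7(14)-en-9-yl acetate | C=C1C[C@H](OC(C)=O)[C@H](Br)C(C)(C)[C@@]12CC[C@](C)(O)[C@@H](Cl)C2 | intermediate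
20 | 9-acetylisoobtusol, (2S,3S,6R,9S,10R)-3,10-dibromo-2-chlorochamigr-7(14)-en-9-yl acetate | C=C1C[C@H](OC(C)=O)[C@H](Br)C(C)(C)[C@@]12CC[C@](C)(Br)[C@@H](Cl)C2 | target

Total step count: 11. Longest linear sequence: 11 steps (from 1 and 2 to 20).

Steps most likely to fail

Step 11. Ionisation of the tertiary C3–O bond is slowed by the neighbouring chlorine, so elimination towards C4 or C15, or attack on the C7 methylene, may outrun substitution. The fallback sets out from 18, also bypasses step 10, and comes back at 20. The epoxide of 18 is deoxygenated with MeReO3 (cat.) and PPh3 (benzene, rt) to the ring-B alkene (6R,9S,10R)-10-bromochamigra-2,7(14)-dien-9-yl acetate F1. F1 is then bromochlorinated (NBS, LiCl, MeCN/CH2Cl2, −30 °C). The more nucleophilic trisubstituted ring alkene should react before the hindered C7 methylene; the bromonium ion should form on the ring-B face remote from C7 and be opened by chloride trans-diaxially at C2, as in the 5α-bromo-6β-chloro adducts of Δ5-steroids, to give 20. Markovnikov opening at C3 is the competing process.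

Step 8. Loss of the silyl group by methanolysis, ionisation of the allylic C10–Br bond to a 2-silyloxyallyl cation, or acid-induced opening of the epoxide may compete with carbocyclisation; the bromide-mediated equilibration at C10 may also give only a modest preference. The fallback replaces the alkyne by a vinyl group and uses a palladium-mediated oxidative cyclisation of a silyl enol ether onto an alkene; it sets out from 11 and comes back at 16 through 15. Semi-hydrogenation of 11 (H2, Pd/CaCO3 poisoned with Pb(OAc)2, quinoline) gives the vinyl epoxide (1S,4R,6R)-4-ethenyl-1-methyl-4-[(3E)-2-methylpent-3-en-2-yl]-7-oxabicyclo[4.1.0]heptane F2. NBS in DMSO/H2O acts on the more reactive chain alkene to give the bromohydrin F3, which IBX oxidises to the α-bromo ketone F4. LiN(SiMe3)2 and t-BuMe2SiOTf give the silyl enol ether F5. With Pd(OAc)2 (one equivalent, MeCN, rt) divalent palladium activates the vinyl group, C8 attacks C7 (6-exo-trig), and β-hydride elimination of the C7 hydrogen from the primary alkylpalladium gives the C7=C14 methylene of 15, which is equilibrated to 16 as in step 8.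

Step 3. The 2-tert-alkyl acrolein 5 may be too hindered for the chiral Lewis acid, so that conversion or facial selectivity is poor. The fallback sets out from 5 and 6 and comes back at 7 by resolution. The Diels–Alder reaction promoted by Me2AlCl (CH2Cl2, −40 °C) gives the racemic aldehyde F6. Condensation with (1R,2R)-N,N′-dimethyl-1,2-diphenylethane-1,2-diamine (molecular sieves, CH2Cl2) gives two diastereomeric aminals, F7 from the (S)-aldehyde and F8 from the (R)-aldehyde, which are separated by chromatography. Mild acid hydrolysis of F7 (aqueous HCl, THF) returns 7.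

Further compounds

F1 | step 11 | (6R,9S,10R)-10-bromochamigra-2,7(14)-dien-9-yl acetate | C=C1C[C@H](OC(C)=O)[C@H](Br)C(C)(C)[C@@]12CCC(C)=CC2
F2 | step 8 | (1S,4R,6R)-4-ethenyl-1-methyl-4-[(3E)-2-methylpent-3-en-2-yl]-7-oxabicyclo[4.1.0]heptane | C/C=C/C(C)(C)[C@]1(C=C)CC[C@]2(C)O[C@@H]2C1
F3 | step 8 | 3-bromo-4-[(1R,3R,6S)-3-ethenyl-6-methyl-7-oxabicyclo[4.1.0]heptan-3-yl]-4-methylpentan-2-ol (both diastereomers relative to the ring) | CC(O)C(Br)C(C)(C)[C@]1(C=C)CC[C@]2(C)O[C@@H]2C1
F4 | step 8 | 3-bromo-4-[(1R,3R,6S)-3-ethenyl-6-methyl-7-oxabicyclo[4.1.0]heptan-3-yl]-4-methylpentan-2-one (both C10 epimers) | CC(=O)C(Br)C(C)(C)[C@]1(C=C)CC[C@]2(C)O[C@@H]2C1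
F5 | step 8 | tert-butyl{[3-bromo-4-[(1R,3R,6S)-3-ethenyl-6-methyl-7-oxabicyclo[4.1.0]heptan-3-yl]-4-methylpent-1-en-2-yl]oxy}dimethylsilane (both C10 epimers) | C=C(O[Si](C)(C)C(C)(C)C)C(Br)C(C)(C)[C@]1(C=C)CC[C@]2(C)O[C@@H]2C1
F6 | step 3 | racemic 4-methyl-1-[(3E)-2-methylpent-3-en-2-yl]cyclohex-3-ene-1-carbaldehyde | C/C=C/C(C)(C)C1(C=O)CC=C(C)CC1
F7 | step 3 | (4R,5R)-1,3-dimethyl-2-[(1S)-4-methyl-1-[(3E)-2-methylpent-3-en-2-yl]cyclohex-3-en-1-yl]-4,5-diphenylimidazolidine | CN1[C@H](c2ccccc2)[C@@H](c2ccccc2)N(C)C1[C@]1(C(C)(C)/C=C/C)CC=C(C)CC1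
F8 | step 3 | (4R,5R)-1,3-dimethyl-2-[(1R)-4-methyl-1-[(3E)-2-methylpent-3-en-2-yl]cyclohex-3-en-1-yl]-4,5-diphenylimidazolidine | CN1[C@H](c2ccccc2)[C@@H](c2ccccc2)N(C)C1[C@@]1(C(C)(C)/C=C/C)CC=C(C)CC1
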